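## Analysis of the target

The target joins two fragments through one oxygen: a trans-fused eudesmane (decalin rings A and B, C1–C15) and a honokiol-type 3,5'-diallylbiphenyl-2',4-diol (rings C and D). The C4 oxygen of the terpene is the ether oxygen on ring C. All four stereocentres lie in the decalin:

- C10 carries the angular methyl (β).
- C5 carries H on the α face (trans fusion).
- C7 is R, with the 2-hydroxypropan-2-yl group β and equatorial, cis to the C10 methyl.
- C4 has its oxygen α and equatorial; the C15 methyl is β, axial and 1,3-syn to the C10 methyl.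

The C4–O–aryl bond is the weak point: a tertiary alkyl aryl ether next to a ring fusion ionises in acid, and the C11 tertiary alcohol dehydrates under the same conditions. The two allyl groups move into conjugation with base or palladium hydrides and do not survive electrophilic oxidants, and ring D carries a free phenol. The difficulty is threefold: a decalin with a quaternary C10 and three further stereocentres, a very hindered ether whose C4 configuration must be fixed, and two tertiary oxygens (C4 and C11) that must be told apart.

The strategy rests on C10 and its ring bonds. C5–C10 and C1–C2 are the two bonds a [4+2] cycloaddition makes when a C2=C3–C4=C5 diene meets a C1=C10 2-propenyl group across the tether C6–C9. The cycloaddition leaves C3=C4 where the ether oxygen must enter, and its triene is the ring-opened, chain-extended form of a p-menthenol that already holds C7 and C11.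

## Retrosynthetic reasoning

**23 ⇒ 22 (C11 O–Si).** The C11 oxygen is carried as a triethylsilyl ether from the first step to the last. This keeps it apart from the C4 oxygen and lets the last step run with fluoride instead of acid, which the C4 ether would not tolerate.

**22 ⇒ 21 (ring C aryl–CH2 bond).** The allyl group of ring C is cut off and replaced by chlorine. The arene that is put on oxygen must be made with an electrophilic oxidant, which an allyl group would not survive; a chloride does, and it stays inert while the bromide reacts. The forward reaction is a cross-coupling of an aryl chloride with an allyl–metal reagent.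

**21 ⇒ 16 + 20 (biaryl bond).** The C–D bond is cut between a bromide on ring C and a boronate on ring D. Ring D then arrives complete, with its allyl group and free phenol, and the coupling must discriminate C–Br from C–Cl.

**16 ⇒ 10 + 14 (O–aryl bond, not C4–O).** Making C4–O by capture of a C4 cation with a phenol would be reversible, would leave the face of attack open and would compete with elimination and ring alkylation. Cutting on the aryl side means the C4–O bond exists beforehand with its configuration, and the arylation happens at oxygen. The forward reaction is aryl transfer from trivalent iodine in 14 to the alkoxide of 10.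

**10 ⇒ 9 ⇒ 8 (C4–O and C3–H).** The tertiary alcohol is traced to the C3=C4 alkene through the α-epoxide 9. The epoxidation face fixes C4, and a hydride at the secondary C3 removes the second oxygen function without touching C4.

**8 ⇒ 7 (C5–C10 and C1–C2).** Both rings are opened at once by a retro-[4+2]. This is the only disconnection that removes the quaternary centre and both rings together, and it leads to an acyclic triene with one stereocentre. The forward reaction must give the trans fusion and place the C7 group equatorial.

**7 ⇒ 6 ⇒ 4 + 5 (two C=CH2 bonds, then C4=C5).** The terminal methylenes C1 and C2 are removed to give ketone and enal carbonyls. The C4=C5 bond is then cut between aldehyde 4 and ylide 5, which brings C3, C4 and C15 and sets the (E) geometry.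

**4 ⇒ 2 ⇒ 1 (C5–C10, ring cleavage).** Keto aldehyde 4 is the product of oxidative cleavage of the ring alkene of 2. The two alkene carbons of 1 are C5 and C10, so the cycloaddition later re-forms the same bond with C10 quaternary and ring A attached; the ring of 1 becomes ring B.

**14 ⇒ 11 + 12 and 20 ⇒ 19 ⇒ 18 ⇒ 17.** The iodonium salt comes from an aryl iodide and an electron-rich arene as the group that stays on iodine. The boronate comes from 4-bromophenol by O-allylation, [3,3] shift of the allyl group to the ortho position and borylation of the bromide.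

## Alternatives that were turned down

**Alternative 1:** The cut is made in ring C and not at oxygen. Two C–C bonds of ring C are removed, so the C4–O bond is already present in an ynol ether A2 whose alkyne carries ring D. Forward, A2 and the 2-pyrone ester A3 combine in an inverse-demand [4+2] cycloaddition, and decarboxylative retro-[4+2] of the bridged adduct gives benzoate A1. The polarisation of both partners places the ester para to the ether oxygen.

- For: no aryl group is forced onto a hindered tertiary oxygen, the C–D biaryl bond comes with the alkyne, and C4 is never near a cation. On these points it is as strong as or stronger than the chosen route.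
- Against: it does not touch the decalin, so an alcohol such as 10 must be made first in any case. An alkynyl ether of a tertiary alcohol with β-hydrogens (C3, C5, C15) is prone to retro-ene loss of a ketene near the temperature the cycloaddition needs. A2 costs about three steps from the alkoxide, and the ester of A1 must become an allyl group by reduction, activation and vinyl coupling.
- Comparison: from 10 this is about eight steps against four. The chosen route offers the shorter end game, and its arylation at iodine also avoids a C4 cation.

**Alternative 2:** The cut removes the C2–C3 bond of ring A and the C4–O bond, leading to the elemane 1,5-diene A5 and the phenol A6. Forward, a divalent palladium catalyst binds the C10 vinyl group of A5, the 2-propenyl terminus C3 attacks C2 through a chair (a Cope-type cyclisation stopped halfway), and A6 captures the tertiary C4 cation to give A4.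

- For: C5, C7 and C10 are bought, ring A and the ether bond form in one step, and two couplings would finish the target. In step count it is clearly stronger than the chosen route.
- Against: the cyclohexyl cation of such catalysed Cope processes normally collapses by fragmentation or proton loss, and a hindered, electron-poor external phenol must outrun both. The C2–palladium bond left behind has β-hydrogens and would sooner eliminate than be protonated. The face of capture at C4 is not controlled, and the new ether and the free C11 alcohol sit in a medium that turns acidic.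
- Comparison: the chosen route pays with more steps but sets C4 by the face of an epoxidation and makes every bond by a reaction of known course.

**Alternative 3:** The whole diol A7 is disconnected to the acyclic diphosphate A8. Forward, a recombinant, magnesium-dependent cyclase ionises A8, closes a ten-membered ring, closes C5–C10 across it and quenches the cations at C11 and C4 as hydroxyl groups.

- For: all four stereocentres and both tertiary C–O bonds form in one step under enzyme control, which no chemical route here matches. Selective silylation of the less hindered C11 hydroxyl would then give 10 in two steps against seven.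
- Against: it needs an expressed enzyme that cannot be bought and a costly substrate at high dilution in buffer. Cyclases of this class often release alkene co-products, and throughput limits the four chemical steps that follow. The two tertiary hydroxyls must be told apart after the fact.
- Comparison: the chosen strategy runs on gram scale with ordinary reagents from an inexpensive monoterpene alcohol, and protects the C11 oxygen before the ring system exists, so the two tertiary oxygens never compete.

Key step: step 5

Remark on the chemistry: eudesmane locants C1–C15 are used for all intermediates, the acyclic ones included; α is the face of the decalin opposite to the C10 methyl group, and the target is read as 4α-O, 5α-H, 7β side chain, 10β-CH3.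

## Route

Step 1
Reactants: 1 (R)-α-terpineol
Product: 2 triethylsilyl ether of (R)-α-terpineol
Conditions: TESOTf, 2,6-lutidine, CH2Cl2, −78 → 0 °C
Reagents that add atoms: triethylsilyl trifluoromethanesulfonate, CC[Si](CC)(CC)OS(=O)(=O)C(F)(F)F
Why: Silylation of a tertiary alcohol with a silyl triflate and a hindered pyridine base is fast at low temperature; the ring alkene and the stereocentre are not touched.

Step 2
Reactants: 2 triethylsilyl ether of (R)-α-terpineol
Product: 4 (3R)-6-oxo-3-[2-(triethylsilyloxy)propan-2-yl]heptanal, via ozonide 3 (not isolated)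
Conditions: O3, CH2Cl2, −78 °C; then PPh3, −78 °C → rt
Reagents that add atoms: ozone, [O-][O+]=O
Why: Ozonolysis with reductive work-up cleaves the only alkene to a methyl ketone (C10) and an aldehyde (C5); C7 is not α to either carbonyl and cannot epimerise, and the silyl ether prevents lactol formation.

Step 3
Reactants: 4 (3R)-6-oxo-3-[2-(triethylsilyloxy)propan-2-yl]heptanal; 5 2-(triphenylphosphoranylidene)propanal
Product: 6 (2E,5R)-2-methyl-8-oxo-5-[2-(triethylsilyloxy)propan-2-yl]non-2-enal
Conditions: toluene, 80 °C
Reagents that add atoms: none
Why: Wittig reaction of a stabilised formyl ylide, which reacts with the aldehyde and not with the methyl ketone and should give the (E)-2-methyl enal, as stabilised ylides do.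

Step 4
Reactants: 6 (2E,5R)-2-methyl-8-oxo-5-[2-(triethylsilyloxy)propan-2-yl]non-2-enal
Product: 7 triethyl({2-[(3E,6R)-3,9-dimethyldeca-1,3,9-trien-6-yl]propan-2-yl}oxy)silane
Conditions: Ph3PCH3Br, KOt-Bu, THF, 0 °C → rt
Reagents that add atoms: methyltriphenylphosphonium bromide, C[P+](c1ccccc1)(c1ccccc1)c1ccccc1.[Br-]
Why: Wittig methylenation turns the enal into the terminal diene and the methyl ketone into the 2-propenyl group in one operation; 1,2-addition of the ylide leaves the (E) C4=C5 bond and C7 as they are.

Step 5
Reactants: 7 triethyl({2-[(3E,6R)-3,9-dimethyldeca-1,3,9-trien-6-yl]propan-2-yl}oxy)silane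
Product: 8 triethylsilyl ether of α-eudesmol (eudesm-3-en-11-yl triethylsilyl ether)
Conditions: toluene (0.02 M), BHT (5 mol%), sealed tube, 220 °C
Reagents that add atoms: none
Why: The triene should undergo a concerted, suprafacial thermal [4+2] cycloaddition (type 1 intramolecular Diels–Alder reaction) between the s-cis diene C2=C3–C4=C5 and the unactivated 1,1-disubstituted alkene C1=C10, forming C1–C2 and C5–C10 together and leaving C3=C4. The closest known reaction type is the thermal cyclisation of 1,7,9-decatrienes with a 2-propenyl dienophile to angularly methylated octalins of the selinane family, which needs about 200–250 °C. Ring A is the cycloadduct cyclohexene itself; ring B closes in the fused mode as the C5–C10 bond spans the four-carbon tether C6–C9, which is chair-like in the transition state. C5 and C10 are set relative to each other by the anti transition state (tether turned away from the diene), which with the (E) C4=C5 bond gives H5 and the C10 methyl trans. Their absolute sense is set by C7: the chair tether places the bulky 2-(triethylsilyloxy)propan-2-yl group equatorial, so the diene adds to the alkene face that puts the C10 methyl cis to that group. The step needs anti over syn and equatorial over axial selectivity; the C4 methyl, cis to C6 on the diene, is expected to penalise the syn array in which the tether folds under C4, and the size of the silyloxy-bearing group secures the equatorial position. The tether length allows only the fused regiochemistry, and the silyl ether, the absence of acid and the radical inhibitor should let the substrate stand the temperature.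

Step 6
Reactants: 8 triethylsilyl ether of α-eudesmol
Product: 9 (3α,4α)-3,4-epoxy-11-(triethylsilyloxy)eudesmane
Conditions: mCPBA, NaHCO3, CH2Cl2, 0 °C
Reagents that add atoms: 3-chloroperoxybenzoic acid, O=C(OO)c1cccc(Cl)c1
Why: Prilezhaev epoxidation of the only alkene; the axial C10 methyl, 1,3 to C4, covers the β face, so the peracid should add from the α face and place the oxygen on C4 with the configuration of the target (C3 and C4 set under substrate control).

Step 7
Reactants: 9 (3α,4α)-3,4-epoxy-11-(triethylsilyloxy)eudesmane
Product: 10 11-(triethylsilyloxy)eudesman-4α-ol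
Conditions: LiEt3BH, THF, 0 °C → reflux; aqueous work-up
Reagents that add atoms: none
Why: Hydride opening of a trisubstituted epoxide by SN2 attack at the secondary carbon C3; the C4–O bond is not broken, so C4 keeps its configuration and the stereocentre at C3 disappears.

Step 8
Reactants: 11 2-bromo-4-chloro-1-iodobenzene; 12 1,3,5-trimethoxybenzene
Product: 14 (2-bromo-4-chlorophenyl)(2,4,6-trimethoxyphenyl)iodonium tosylate, via hydroxy(tosyloxy)iodoarene 13 (not isolated)
Conditions: mCPBA, TsOH·H2O, MeCN, 55 °C; then 12, 55 °C → rt
Reagents that add atoms: 4-methylbenzenesulfonic acid monohydrate, Cc1ccc(S(=O)(=O)O)cc1.O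
Why: One-pot diaryliodonium synthesis: the peracid oxidises the aryl iodide to a trivalent iodine tosylate, which then substitutes the electron-rich arene 12 at its only type of C–H position.

Step 9
Reactants: 10 11-(triethylsilyloxy)eudesman-4α-ol; 14 (2-bromo-4-chlorophenyl)(2,4,6-trimethoxyphenyl)iodonium tosylate
Product: 16 4α-(2-bromo-4-chlorophenoxy)-11-(triethylsilyloxy)eudesmane, via sodium alkoxide 15 (not isolated)
Conditions: NaH, THF, 0 °C → rt; then 14, toluene, rt → 40 °C
Reagents that add atoms: none
Why: Metal-free O-arylation of an alkoxide with a diaryliodonium salt (ligand exchange at iodine, then ligand coupling), a reaction type used for congested tertiary alkyl aryl ethers; the electron-poor, ortho-substituted aryl group is the one transferred and the trimethoxyphenyl group leaves as its iodide. C4 takes no part, so its configuration is retained.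

Step 10
Reactants: 17 4-bromophenol
Product: 18 1-bromo-4-(prop-2-en-1-yloxy)benzene
Conditions: allyl bromide, K2CO3, acetone, reflux
Reagents that add atoms: allyl bromide, C=CCBr
Why: Williamson ether synthesis of a phenoxide with a reactive allylic bromide.

Step 11
Reactants: 18 1-bromo-4-(prop-2-en-1-yloxy)benzene
Product: 19 4-bromo-2-(prop-2-en-1-yl)phenol
Conditions: N,N-diethylaniline, 200 °C
Reagents that add atoms: none
Why: Aromatic Claisen rearrangement ([3,3]-sigmatropic shift, then tautomerisation); the two ortho positions are equivalent and the para position is blocked by bromine.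

Step 12
Reactants: 19 4-bromo-2-(prop-2-en-1-yl)phenol
Product: 20 2-(prop-2-en-1-yl)-4-(4,4,5,5-tetramethyl-1,3,2-dioxaborolan-2-yl)phenol
Conditions: B2pin2, Pd(dppf)Cl2, KOAc, dioxane, 90 °C
Reagents that add atoms: bis(pinacolato)diboron, CC1(C)OB(OC1(C)C)B1OC(C)(C)C(C)(C)O1
Why: Miyaura borylation of an aryl bromide; acetate as the base leaves the phenol and the allyl group alone.

Step 13
Reactants: 16 4α-(2-bromo-4-chlorophenoxy)-11-(triethylsilyloxy)eudesmane; 20 2-(prop-2-en-1-yl)-4-(4,4,5,5-tetramethyl-1,3,2-dioxaborolan-2-yl)phenol
Product: 21 5'-chloro-3-(prop-2-en-1-yl)-2'-{[11-(triethylsilyloxy)eudesman-4α-yl]oxy}biphenyl-4-ol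
Conditions: Pd(dppf)Cl2, K3PO4, dioxane/H2O, 80 °C
Reagents that add atoms: none
Why: Suzuki–Miyaura coupling; with a bisphosphine palladium catalyst oxidative addition should take place at C–Br and not at C–Cl, and aqueous phosphate is mild enough for the silyl ether, the tertiary ether and the free phenol.

Step 14
Reactants: 21 5'-chloro-3-(prop-2-en-1-yl)-2'-{[11-(triethylsilyloxy)eudesman-4α-yl]oxy}biphenyl-4-ol
Product: 22 3,5'-di(prop-2-en-1-yl)-2'-{[11-(triethylsilyloxy)eudesman-4α-yl]oxy}biphenyl-4-ol
Conditions: allylSnBu3, Pd2(dba)3, P(t-Bu)3, CsF, dioxane, 90 °C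
Reagents that add atoms: allyltributylstannane, C=CC[Sn](CCCC)(CCCC)CCCC
Why: Stille coupling of an aryl chloride, made possible by the bulky electron-rich phosphine and fluoride activation of the stannane; reductive elimination from the aryl(allyl)palladium gives the allyl arene. Any loss of the silyl group here is harmless because step 15 removes it.

Step 15
Reactants: 22 3,5'-di(prop-2-en-1-yl)-2'-{[11-(triethylsilyloxy)eudesman-4α-yl]oxy}biphenyl-4-ol
Product: 23 3,5'-di(prop-2-en-1-yl)-2'-[(11-hydroxyeudesman-4α-yl)oxy]biphenyl-4-ol (target)
Conditions: TBAF, THF, rt → 50 °C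
Reagents that add atoms: none
Why: Fluoride-induced cleavage of the triethylsilyl ether; the non-acidic conditions leave the tertiary alkyl aryl ether and both allyl groups intact.

## Compound list

1 | (R)-α-terpineol, 2-[(1R)-4-methylcyclohex-3-en-1-yl]propan-2-ol | CC1=CC[C@H](C(C)(C)O)CC1 | starting material
2 | triethyl({2-[(1R)-4-methylcyclohex-3-en-1-yl]propan-2-yl}oxy)silane | CC1=CC[C@H](C(C)(C)O[Si](CC)(CC)CC)CC1 | intermediate
3 | ozonide of 2, 1-methyl-4-[2-(triethylsilyloxy)propan-2-yl]-7,8,9-trioxabicyclo[4.2.1]nonane (side-chain carbon as in 2, mixture at the bridgeheads) | CC12CC[C@@H](C(C)(C)O[Si](CC)(CC)CC)CC(OO1)O2 | intermediate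
4 | (3R)-6-oxo-3-[2-(triethylsilyloxy)propan-2-yl]heptanal | CC(=O)CC[C@@H](C(C)(C)O[Si](CC)(CC)CC)CC=O | intermediate
5 | 2-(triphenylphosphoranylidene)propanal | CC(C=O)=P(c1ccccc1)(c1ccccc1)c1ccccc1 | starting material
6 | (2E,5R)-2-methyl-8-oxo-5-[2-(triethylsilyloxy)propan-2-yl]non-2-enal | CC(=O)CC[C@@H](C(C)(C)O[Si](CC)(CC)CC)C/C=C(\C)C=O | intermediate
7 | triethyl({2-[(3E,6R)-3,9-dimethyldeca-1,3,9-trien-6-yl]propan-2-yl}oxy)silane | C=C/C(C)=C/C[C@H](C(C)(C)O[Si](CC)(CC)CC)CCC(C)=C | intermediate
8 | triethylsilyl ether of α-eudesmol, triethyl({2-[(2R,4aR,8aR)-4a,8-dimethyl-1,2,3,4,4a,5,6,8a-octahydronaphthalen-2-yl]propan-2-yl}oxy)silane | CC1=CCC[C@]2(C)CC[C@@H](C(C)(C)O[Si](CC)(CC)CC)C[C@H]21 | intermediate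
9 | (3α,4α)-3,4-epoxy-11-(triethylsilyloxy)eudesmane (5α-H, 7β side chain, 10β-CH3) | C[C@@]12O[C@@H]1CC[C@]3(C)CC[C@@H](C(C)(C)O[Si](CC)(CC)CC)C[C@@H]23 | intermediate
10 | 11-(triethylsilyloxy)eudesman-4α-ol (4β-CH3, 5α-H, 7β side chain, 10β-CH3) | O[C@]1(C)CCC[C@]2(C)CC[C@@H](C(C)(C)O[Si](CC)(CC)CC)C[C@H]21 | intermediate
11 | 2-bromo-4-chloro-1-iodobenzene | Clc1ccc(I)c(Br)c1 | starting material
12 | 1,3,5-trimethoxybenzene | COc1cc(OC)cc(OC)c1 | starting material
13 | 2-bromo-4-chloro-1-[hydroxy(tosyloxy)-λ3-iodanyl]benzene | Cc1ccc(S(=O)(=O)OI(O)c2ccc(Cl)cc2Br)cc1 | intermediate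
14 | (2-bromo-4-chlorophenyl)(2,4,6-trimethoxyphenyl)iodonium 4-methylbenzenesulfonate | COc1cc(OC)c([I+]c2ccc(Cl)cc2Br)c(OC)c1.Cc1ccc(S(=O)(=O)[O-])cc1 | intermediate
15 | sodium alkoxide of 10 | [Na+].[O-][C@]1(C)CCC[C@]2(C)CC[C@@H](C(C)(C)O[Si](CC)(CC)CC)C[C@H]21 | intermediate
16 | 4α-(2-bromo-4-chlorophenoxy)-11-(triethylsilyloxy)eudesmane | Clc1ccc(O[C@]2(C)CCC[C@]3(C)CC[C@@H](C(C)(C)O[Si](CC)(CC)CC)C[C@H]32)c(Br)c1 | intermediate
17 | 4-bromophenol | Oc1ccc(Br)cc1 | starting material
18 | 1-bromo-4-(prop-2-en-1-yloxy)benzene | C=CCOc1ccc(Br)cc1 | intermediate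
19 | 4-bromo-2-(prop-2-en-1-yl)phenol | C=CCc1cc(Br)ccc1O | intermediate
20 | 2-(prop-2-en-1-yl)-4-(4,4,5,5-tetramethyl-1,3,2-dioxaborolan-2-yl)phenol | C=CCc1cc(B2OC(C)(C)C(C)(C)O2)ccc1O | intermediate
21 | 5'-chloro-3-(prop-2-en-1-yl)-2'-{[11-(triethylsilyloxy)eudesman-4α-yl]oxy}biphenyl-4-ol | Clc1ccc(O[C@]2(C)CCC[C@]3(C)CC[C@@H](C(C)(C)O[Si](CC)(CC)CC)C[C@H]32)c(-c2ccc(O)c(CC=C)c2)c1 | intermediate
22 | 3,5'-di(prop-2-en-1-yl)-2'-{[11-(triethylsilyloxy)eudesman-4α-yl]oxy}biphenyl-4-ol | C=CCc1ccc(O[C@]2(C)CCC[C@]3(C)CC[C@@H](C(C)(C)O[Si](CC)(CC)CC)C[C@H]32)c(-c2ccc(O)c(CC=C)c2)c1 | intermediate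
23 | 3,5'-di(prop-2-en-1-yl)-2'-[(11-hydroxyeudesman-4α-yl)oxy]biphenyl-4-ol, CNP0219722.1 | C=CCc1ccc(O[C@]2(C)CCC[C@]3(C)CC[C@@H](C(C)(C)O)C[C@H]32)c(-c2ccc(O)c(CC=C)c2)c1 | target

## Step count and least certain steps

Total step count: 15. Longest linear sequence: 11 steps from 1 (steps 1–7, 9, 13, 14 and 15). Steps 8 and 10–12 make the two aryl fragments.

**Step 5 (key step).** The syn transition state (cis fusion) or the chair with an axial C7 group may compete, and the diene may oligomerise before a slow cycloaddition to a quaternary centre is complete. The syn array relieves the contact between the endo C10 methyl and the C4 methyl, so the preference may be small.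

Fallback, from 2 back to 8: the ring of 2 is kept as ring B and ring A is annulated stepwise. Hydroboration–oxidation of 2 (BH3·THF; NaOH, H2O2) gives the secondary alcohol (5R)-2-methyl-5-[2-(triethylsilyloxy)propan-2-yl]cyclohexan-1-ol F1. Oxidation with Dess–Martin periodinane and equilibration with NaOMe give the trans ketone (2R,5R)-2-methyl-5-[2-(triethylsilyloxy)propan-2-yl]cyclohexan-1-one F2. Condensation with (R)-1-phenylethylamine gives the imine F3, whose more substituted enamine tautomer adds to pent-1-en-3-one under control of the auxiliary. Hydrolysis with aqueous AcOH gives the 1,5-diketone F4 with the C10 quaternary centre. Aldol condensation (NaOMe, MeOH) closes ring A to the enone 11-(triethylsilyloxy)eudesm-4-en-3-one F5. Dissolving-metal reduction (Li, NH3, THF) sets the trans fusion and gives the lithium C3–C4 enolate F6, which is trapped with PhNTf2 as the enol triflate F7. Reduction with Pd(OAc)2, PPh3, Bu3N and HCO2H gives 8.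

**Step 9.** The hindered tertiary alkoxide may act as a base toward the iodonium salt (aryne formation and cine substitution, giving regioisomeric ethers), or ligand coupling may be slow enough for decomposition of the salt to win.

Fallback, from 15 back to 16: nucleophilic aromatic substitution replaces aryl transfer from iodine. Alkoxide 15 is treated with 4-chloro-1-fluoro-2-nitrobenzene in DMF to give the 4-chloro-2-nitrophenyl ether F8. The nitro group is reduced with Fe and NH4Cl in aqueous EtOH to the aniline F9. This is diazotised with t-BuONO in MeCN to the diazonium salt F10 and converted in the same flask with CuBr2 (Sandmeyer bromination) into 16.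

**Step 7.** Hydride must enter at C3 against the trans-diaxial (Fürst–Plattner) preference of the rigid ring, because diaxial opening would need attack at the tertiary C4 under the C10 methyl. The opening may therefore be slow, and base-induced isomerisation of the epoxide to an allylic alcohol may compete.

Fallback, from 8 back to 10: Mukaiyama hydration of the C3=C4 alkene (Co(acac)2, PhSiH3, O2, THF). Hydrogen-atom transfer puts hydrogen on C3, and the tertiary C4 radical is expected to take up oxygen from the α face, away from the C10 methyl. This gives 10 directly and makes no new compound.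

**Step 14.** Palladium hydride species may move the allyl double bonds (the new one and that of ring D) into conjugation at the temperature needed for oxidative addition to an electron-rich aryl chloride, and the ring D phenoxide may undergo C–O coupling.

Fallback, from 21 back to 23: the polarity is reversed. The phenol of 21 is silylated (TBSCl, imidazole, DMF) to the silyl ether F11. The C–Cl bond is borylated (B2pin2, Pd(OAc)2, XPhos, KOAc, dioxane) to the aryl boronate F12. This is coupled with allyl bromide (Pd(PPh3)4, K3PO4, toluene, 60 °C) to the bis-silyl ether F13. The conditions of step 15 then remove both silyl groups and give 23.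

## Further compounds

F1 | step 5 | (5R)-2-methyl-5-[2-(triethylsilyloxy)propan-2-yl]cyclohexan-1-ol (mixture at C1 and C2) | CC1CC[C@@H](C(C)(C)O[Si](CC)(CC)CC)CC1O
F2 | step 5 | (2R,5R)-2-methyl-5-[2-(triethylsilyloxy)propan-2-yl]cyclohexan-1-one | C[C@@H]1CC[C@@H](C(C)(C)O[Si](CC)(CC)CC)CC1=O
F3 | step 5 | N-[(1R)-1-phenylethyl] imine of F2 (C2 equilibrating) | CC1CC[C@@H](C(C)(C)O[Si](CC)(CC)CC)CC1=N[C@H](C)c1ccccc1
F4 | step 5 | 2-methyl-2-(3-oxopentyl)-5-[2-(triethylsilyloxy)propan-2-yl]cyclohexan-1-one (C2 methyl cis to the C5 group) | CCC(=O)CC[C@]1(C)CC[C@@H](C(C)(C)O[Si](CC)(CC)CC)CC1=O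
F5 | step 5 | 11-(triethylsilyloxy)eudesm-4-en-3-one | CC1=C2C[C@H](C(C)(C)O[Si](CC)(CC)CC)CC[C@@]2(C)CCC1=O
F6 | step 5 | lithium enolate, lithium 11-(triethylsilyloxy)eudesm-3-en-3-olate | CC1=C([O-])CC[C@]2(C)CC[C@@H](C(C)(C)O[Si](CC)(CC)CC)C[C@H]21.[Li+]
F7 | step 5 | 11-(triethylsilyloxy)eudesm-3-en-3-yl trifluoromethanesulfonate | CC1=C(OS(=O)(=O)C(F)(F)F)CC[C@]2(C)CC[C@@H](C(C)(C)O[Si](CC)(CC)CC)C[C@H]21
F8 | step 9 | 4α-(4-chloro-2-nitrophenoxy)-11-(triethylsilyloxy)eudesmane | O=[N+]([O-])c1cc(Cl)ccc1O[C@]1(C)CCC[C@]2(C)CC[C@@H](C(C)(C)O[Si](CC)(CC)CC)C[C@H]21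
F9 | step 9 | 5-chloro-2-{[11-(triethylsilyloxy)eudesman-4α-yl]oxy}aniline | Nc1cc(Cl)ccc1O[C@]1(C)CCC[C@]2(C)CC[C@@H](C(C)(C)O[Si](CC)(CC)CC)C[C@H]21
F10 | step 9 | 5-chloro-2-{[11-(triethylsilyloxy)eudesman-4α-yl]oxy}benzenediazonium bromide | N#[N+]c1cc(Cl)ccc1O[C@]1(C)CCC[C@]2(C)CC[C@@H](C(C)(C)O[Si](CC)(CC)CC)C[C@H]21.[Br-]
F0 | step 7 | none | none
F11 | step 14 | tert-butyldimethylsilyl ether of 21 | CC(C)(C)[Si](C)(C)Oc1ccc(-c2cc(Cl)ccc2O[C@]2(C)CCC[C@]3(C)CC[C@@H](C(C)(C)O[Si](CC)(CC)CC)C[C@H]32)cc1CC=C
F12 | step 14 | pinacol boronate from F11 (boron in place of chlorine) | CC(C)(C)[Si](C)(C)Oc1ccc(-c2cc(B3OC(C)(C)C(C)(C)O3)ccc2O[C@]2(C)CCC[C@]3(C)CC[C@@H](C(C)(C)O[Si](CC)(CC)CC)C[C@H]32)cc1CC=C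
F13 | step 14 | tert-butyldimethylsilyl ether of 22 | CC(C)(C)[Si](C)(C)Oc1ccc(-c2cc(CC=C)ccc2O[C@]2(C)CCC[C@]3(C)CC[C@@H](C(C)(C)O[Si](CC)(CC)CC)C[C@H]32)cc1CC=C
A1 | alternative 1 | methyl 4-{[11-(triethylsilyloxy)eudesman-4α-yl]oxy}-3-[4-(tert-butyldimethylsilyloxy)-3-(prop-2-en-1-yl)phenyl]benzoate | C=CCc1cc(-c2cc(C(=O)OC)ccc2O[C@]2(C)CCC[C@]3(C)CC[C@@H](C(C)(C)O[Si](CC)(CC)CC)C[C@H]32)ccc1O[Si](C)(C)C(C)(C)C
A2 | alternative 1 | ynol ether, 4α-{[4-(tert-butyldimethylsilyloxy)-3-(prop-2-en-1-yl)phenyl]ethynyloxy}-11-(triethylsilyloxy)eudesmane | C=CCc1cc(C#CO[C@]2(C)CCC[C@]3(C)CC[C@@H](C(C)(C)O[Si](CC)(CC)CC)C[C@H]32)ccc1O[Si](C)(C)C(C)(C)C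
A3 | alternative 1 | methyl coumalate, methyl 2-oxo-2H-pyran-5-carboxylate | COC(=O)C1=COC(=O)C=C1
A4 | alternative 2 | 4α-(2-bromo-4-chlorophenoxy)eudesman-11-ol | Clc1ccc(O[C@]2(C)CCC[C@]3(C)CC[C@@H](C(C)(C)O)C[C@H]32)c(Br)c1
A5 | alternative 2 | elemol | C=C[C@]1(C)CC[C@@H](C(C)(C)O)C[C@H]1C(C)=C
A6 | alternative 2 | 2-bromo-4-chlorophenol | Oc1ccc(Cl)cc1Br
A7 | alternative 3 | cryptomeridiol, eudesmane-4α,11-diol | O[C@]1(C)CCC[C@]2(C)CC[C@@H](C(C)(C)O)C[C@H]21
A8 | alternative 3 | (2E,6E)-farnesyl diphosphate | CC(C)=CCC/C(C)=C/CC/C(C)=C/COP(=O)(O)OP(=O)(O)O
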